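Numbering: C1 bears the methylidene, C5 the gem-dimethyl pair, C6/C10 are fusion carbons, C9 is quaternary. The route cuts the seven-membered ring A at C2–C3 and C5–C6. C3–C4–C5 is a 1,1-dimethylallyl unit, and C2=C1–C10=C6 is a diene once C1 is an enol silane on cyclopentene ring B. One (4+3) cycloaddition of the dimethyl oxyallyl cation closes ring A, forges both bonds, sets C6 and leaves C1 and C4 as distinguishable carbonyl groups. The precursor is a 1-(1-silyloxyvinyl)cyclopentene carrying C9 (methyl, silyloxymethyl). Later the arm becomes a carboxyl group, and the derived C9 radical is joined to a ribose-derived cyclopentenone that is reshaped into the dioxabicyclooctanone.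

Key step: step 8

Remarks on the chemistry
- **Side-unit labels (2,7-dioxabicyclo[3.2.1]octan-3-one numbering):** C1' acetal bridgehead, O2', C3' lactone carbonyl, C4' CHOAc, C5' bridgehead CH, C6' CHCO2Me, O7', C8' one-carbon bridge bonded to C9.
- **Labels on enone 27:** its ring carbons are labelled by their destination. C8' is the β-carbon, C5' the α-carbon, C4' the carbonyl carbon, and C3' and C1' are the acetonide carbons next to C4' and C8'.
- **Assumption:** 7, 27 and 30 are purchased; 27 is the (3aR,6aR) enone obtainable from D-ribose.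
- **Epimer mixtures:** C4 in 17–19 and C3' in 41 are carried as epimer mixtures, because both centres vanish.
- **C9 as a stereochemical relay:** it is set in step 1 and steers C6 in step 8. It is planarised in step 17, where the arm carbon leaves as CO2. It is rebuilt in the same step under control of C10 and C6.
- **Where each stereocentre is set:** C6 in step 8, C10 in step 12, C9 and C8' in step 17, C5' in step 18, C4' in step 19, C6' in step 20, C1' in step 23.

Step 1
Reactants: 1 methyl 2-oxocyclopentane-1-carboxylate; 2 iodomethane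
Product: 3 methyl (R)-1-methyl-2-oxocyclopentane-1-carboxylate
Conditions: MeI, chiral C2-symmetric N-spiro bis(binaphthyl)ammonium bromide (3,4,5-trifluorophenyl-substituted, 1 mol %, enantiomer that gives R), K2CO3 (sat. aq.), toluene, 0 °C
Reagents that add atoms: iodomethane (2), CI
Why: Asymmetric phase-transfer C-alkylation of a cyclic β-keto ester, in which the chiral ammonium cation pairs with the enolate and shields one face so that MeI sets quaternary C9 as R, any minor enantiomer being shed later as a diastereomer once enantiopure 27 is attached.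

Step 2
Reactants: 3 methyl (R)-1-methyl-2-oxocyclopentane-1-carboxylate
Product: 4 methyl (R)-1-methyl-2-(trifluoromethylsulfonyloxy)cyclopent-2-ene-1-carboxylate
Conditions: LiN(SiMe3)2, THF, −78 °C; PhNTf2, −78 °C → 0 °C
Reagents that add atoms: N-phenylbis(trifluoromethanesulfonimide), O=S(=O)(N(c1ccccc1)S(=O)(=O)C(F)(F)F)C(F)(F)F
Why: Kinetic enolate triflation; C9 is fully substituted, so the ketone can enolise only towards C6 and a single enol triflate should form without touching C9.

Step 3
Reactants: 4 methyl (R)-1-methyl-2-(trifluoromethylsulfonyloxy)cyclopent-2-ene-1-carboxylate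
Product: 5 (S)-5-(hydroxymethyl)-5-methylcyclopent-1-en-1-yl triflate
Conditions: i-Bu2AlH (2.5 equiv), CH2Cl2, −78 °C → 0 °C; Rochelle salt work-up
Reagents that add atoms: none
Why: Ester reduction with i-Bu2AlH, which leaves vinyl triflates intact at low temperature and avoids a reduce-then-reoxidise detour at C10.

Step 4
Reactants: 5 (S)-5-(hydroxymethyl)-5-methylcyclopent-1-en-1-yl triflate
Product: 6 (S)-5-methyl-5-(triisopropylsilyloxymethyl)cyclopent-1-en-1-yl triflate
Conditions: i-Pr3SiOTf, 2,6-lutidine, CH2Cl2, 0 °C
Reagents that add atoms: triisopropylsilyl triflate, CC(C)[Si](OS(=O)(=O)C(F)(F)F)(C(C)C)C(C)C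
Why: Silyl ether formation; the reactive silyl triflate overcomes the neopentyl hindrance and installs the large group that is to bias ring B in step 8.

Step 5
Reactants: 6 (S)-5-methyl-5-(triisopropylsilyloxymethyl)cyclopent-1-en-1-yl triflate; 7 tributyl(1-ethoxyvinyl)stannane
Product: 9 (R)-1-[5-methyl-5-(triisopropylsilyloxymethyl)cyclopent-1-en-1-yl]ethanone, via ethoxydiene 8 (not isolated)
Conditions: Pd(PPh3)4 (5 mol %), LiCl (3 equiv), THF, reflux; then 1 M HCl, rt
Reagents that add atoms: tributyl(1-ethoxyvinyl)stannane (7), C=C(OCC)[Sn](CCCC)(CCCC)CCCC; water, O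
Why: Stille coupling of a vinyl triflate on zerovalent palladium (chloride-assisted) followed by mild acid hydrolysis of the enol ether, which the primary TIPS ether survives.

Step 6
Reactants: 9 (R)-1-[5-methyl-5-(triisopropylsilyloxymethyl)cyclopent-1-en-1-yl]ethanone
Product: 10 (R)-1-[1-(tert-butyldimethylsilyloxy)vinyl]-5-methyl-5-(triisopropylsilyloxymethyl)cyclopent-1-ene
Conditions: t-BuMe2SiOTf, Et3N, CH2Cl2, 0 °C
Reagents that add atoms: tert-butyldimethylsilyl triflate, CC(C)(C)[Si](C)(C)OS(=O)(=O)C(F)(F)F
Why: Soft enolisation and O-silylation of a methyl enone, in which the acetyl CH3 is deprotonated faster than the remote C7 position and the cross-conjugated 2-silyloxydiene should result.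

Step 7
Reactants: 11 3-methylbutan-2-one
Product: 13 1,3-dibromo-3-methylbutan-2-one, via monobromide 12 (not isolated)
Conditions: Br2 (2 equiv), HBr (cat.), AcOH, 10 °C → rt
Reagents that add atoms: bromine, BrBr
Why: Acid-catalysed α-bromination; the more substituted enol reacts first at the tertiary carbon, after which the second bromine can enter only the methyl group.

Step 8
Reactants: 10 (R)-1-[1-(tert-butyldimethylsilyloxy)vinyl]-5-methyl-5-(triisopropylsilyloxymethyl)cyclopent-1-ene; 13 1,3-dibromo-3-methylbutan-2-one
Product: 16 hydroazulenone cycloadduct (C4 ketone; C1=C10 TBS enol ether; C5 gem-dimethyl; C5 cis to the C9 methyl), via oxyallyl cation 14 (not isolated), via zwitterion 15 (not isolated)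
Conditions: Zn–Cu couple (3 equiv), 13 (2 equiv, slow addition), DME, −10 °C → rt
Reagents that add atoms: 1,3-dibromo-3-methylbutan-2-one (13), BrCC(=O)C(C)(C)Br
Why: Zinc reduces 13 to the zinc-bound 1,1-dimethyl oxyallyl cation 14, whose unhindered CH2 terminus is attacked by the most nucleophilic diene carbon C2 to give zwitterion 15, a zinc enolate tethered to an O-silylated cyclopentenyl ketone. The tertiary enolate carbon C5 then adds to C6 of that siloxyallyl cation in a 7-endo-trig closure that completes ring A and regenerates the enol silane at C1=C10; overall this is the reductive (4+3) cycloaddition of α,α'-dibromo ketones with open-chain 1,3-dienes, which is established for this same dimethyl oxyallyl unit. The regiochemistry (C2 to CH2, C6 to CMe2) follows from the polarity of the siloxydiene and the steric bias of the cation, so the gem-dimethyl group ends at C5. The only new stereocentre, C6, is controlled by C9: the tether should sweep over the ring B face that carries the small methyl group, away from CH2OTIPS, which places C5 cis to the C9 methyl. Five-ring closure at C1 would create two adjacent fully substituted carbons and O-closure is reversible under ZnBr2, so both should drain into the seven-membered ketone, while the bulky TBS group slows silyl loss from 15. C4 emerges as a free ketone and C1 as a masked one, which allows C4 to be removed selectively.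

Step 9
Reactants: 16 hydroazulenone cycloadduct
Product: 17 C4 alcohol (epimer mixture at C4)
Conditions: LiAlH4, Et2O, 0 °C
Reagents that add atoms: none
Why: Hydride reduction of the only free carbonyl group; the tetrasubstituted enol silane and the TIPS ether are inert, and the carbinol configuration is irrelevant because C4 becomes CH2.

Step 10
Reactants: 17 C4 alcohol; 2 iodomethane
Product: 19 O-(C4) S-methyl xanthate, via potassium xanthate 18 (not isolated)
Conditions: KN(SiMe3)2, THF, 0 °C; CS2; MeI, rt
Reagents that add atoms: carbon disulfide, S=C=S; iodomethane (2), CI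
Why: Xanthate formation, the first half of the Barton–McCombie deoxygenation, with a strong potassium base because the carbinol is flanked by the quaternary C5.

Step 11
Reactants: 19 O-(C4) S-methyl xanthate
Product: 20 C4-deoxygenated enol silane
Conditions: Bu3SnH, AIBN (cat.), toluene, 100 °C
Reagents that add atoms: none
Why: Barton–McCombie radical deoxygenation; the stannyl radical adds to C=S and the released secondary C4 radical should be quenched by Bu3SnH faster than any strained transannular addition to the C1=C10 enol silane.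

Step 12
Reactants: 20 C4-deoxygenated enol silane
Product: 21 cis-fused C1 ketone (H10 cis to H6; TIPS ether retained)
Conditions: Bu4NF/AcOH (1:1), THF, −20 °C
Reagents that add atoms: none
Why: Fluoride cleavage of the enol silane with kinetic C-protonation in a buffered medium; the proton should reach C10 on the face of H6 because the other face is roofed by ring A, a C5 methyl and the C9 methyl, which gives the cis fusion while the less labile primary TIPS ether stays.

Step 13
Reactants: 21 cis-fused C1 ketone
Product: 22 C1-methylidene hydroazulene TIPS ether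
Conditions: Zn, CH2Br2, TiCl4, THF (reagent aged at 5 °C); then 21, CH2Cl2, 0 °C → rt
Reagents that add atoms: dibromomethane, BrCBr
Why: Lombardo–Takai methylenation with a non-basic gem-dizinc/titanium reagent, chosen because it converts hindered enolisable ketones without epimerising the α-centre C10.

Step 14
Reactants: 22 C1-methylidene hydroazulene TIPS ether
Product: 23 C9-hydroxymethyl hydroazulene
Conditions: Bu4NF, THF, rt
Reagents that add atoms: none
Why: Fluoride desilylation; no other group in 22 reacts with Bu4NF.

Step 15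
Reactants: 23 C9-hydroxymethyl hydroazulene
Product: 25 hydroazulene-9-carboxylic acid, via aldehyde 24 (not isolated)
Conditions: 1-methyl-2-azaadamantane N-oxoammonium tetrafluoroborate (5 mol %), NaClO2 (3 equiv), MeCN/phosphate buffer pH 6.8, rt
Reagents that add atoms: sodium chlorite, [Na+].[O-]Cl=O
Why: Oxoammonium-catalysed oxidation to the aldehyde with in situ chlorite (Pinnick-type) oxidation to the acid; the unhindered azaadamantane catalyst accepts neopentyl alcohols and consumes the hypochlorite by-product, which protects the 1,1-disubstituted alkene.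

Step 16
Reactants: 25 hydroazulene-9-carboxylic acid
Product: 26 N-acyloxyphthalimide of 25
Conditions: N-hydroxyphthalimide, DCC, DMAP (cat.), CH2Cl2, rt
Reagents that add atoms: N-hydroxyphthalimide, O=C1c2ccccc2C(=O)N1O
Why: Steglich-type esterification to the redox-active ester; no stereocentre is affected.

Step 17
Reactants: 26 N-acyloxyphthalimide of 25; 27 (3aR,6aR)-2,2-dimethyl-3a,6a-dihydrocyclopenta[d][1,3]dioxol-4-one
Product: 29 coupled acetonide cyclopentanone (C9–C8' bond on the H6/H10 face; C9 anti to the acetonide on the five-membered ring), via C9 radical 28 (not isolated)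
Conditions: 27 (1.5 equiv), Ru(bpy)3(PF6)2 (1 mol %), Hantzsch ester (1.5 equiv), i-Pr2NEt, CH2Cl2, blue LEDs, rt
Reagents that add atoms: enone 27, O=C1C=C[C@H]2OC(C)(C)O[C@@H]12
Why: Photoredox decarboxylative Giese addition, in which single-electron reduction of 26 releases CO2, phthalimide anion and the planar radical 28, which should bond on its convex face (that of H10 and H6, anti to C1) to the β-carbon of 27 on the face opposite the acetonide, so that C9 is rebuilt in its original sense and C8' is set before the Hantzsch ester delivers hydrogen to C5'.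

Step 18
Reactants: 29 coupled acetonide cyclopentanone; 30 methyl bromoacetate
Product: 31 C5'-(methoxycarbonylmethyl) ketone (side chain trans to C9 and cis to the acetonide)
Conditions: LiN(SiMe3)2, THF, −78 °C; 30, DMPU, −78 °C → −30 °C
Reagents that add atoms: methyl bromoacetate (30), COC(=O)CBr
Why: Kinetic enolate alkylation; the base should remove a C5' proton rather than the acetonide-flanked C3' proton, and the electrophile enters trans to the very large C8' substituent, which is also the thermodynamic arrangement at this epimerisable centre.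

Step 19
Reactants: 31 C5'-(methoxycarbonylmethyl) ketone
Product: 33 cis-fused γ-lactone (O4' acylated by the side-chain carboxyl carbon), via hydroxy ester 32 (not isolated)
Conditions: NaBH4, MeOH, −20 °C → rt
Reagents that add atoms: none
Why: Substrate-controlled borohydride reduction from the convex face of the acetonide-fused cyclopentanone should give the C4' alcohol cis to the acetonide and to the acetate arm, and the alkoxide then lactonises (5-exo-trig).

Step 20
Reactants: 33 cis-fused γ-lactone
Product: 34 C6'-hydroxy lactone (OH cis to H5' and trans to C8')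
Conditions: KN(SiMe3)2, THF, −78 °C; 2-(phenylsulfonyl)-3-phenyloxaziridine; AcOH quench
Reagents that add atoms: 2-(phenylsulfonyl)-3-phenyloxaziridine, O=S(=O)(N1OC1c1ccccc1)c1ccccc1
Why: Davis enolate hydroxylation; the lactone enolate is open only on its convex face, away from the cyclopentane and the acetonide, which sets C6' in the configuration required in 42.

Step 21
Reactants: 34 C6'-hydroxy lactone
Product: 35 C6'-triethylsilyloxy lactone
Conditions: Et3SiCl, imidazole, DMF, 0 °C → rt
Reagents that add atoms: chlorotriethylsilane, CC[Si](Cl)(CC)CC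
Why: Silyl protection of the C6' hydroxyl as an acid-labile ether, so that only O4' is acetylated in step 22.

Step 22
Reactants: 35 C6'-triethylsilyloxy lactone; 2 iodomethane
Product: 38 C4' acetate methyl ester (acetonide and TES ether retained), via lithium carboxylate 36 (not isolated), via hydroxy ester 37 (not isolated)
Conditions: LiOH (1.1 equiv), THF/H2O, 0 °C; evaporate; MeI, DMF, rt; evaporate; Ac2O, DMAP (cat.), pyridine, CH2Cl2, 0 °C
Reagents that add atoms: lithium hydroxide, [Li+].[OH-]; iodomethane (2), CI; acetic anhydride, CC(=O)OC(C)=O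
Why: Saponification, carboxylate O-alkylation and DMAP-catalysed acetylation are run without isolating the hydroxy ester, so that O4' is capped before it can relactonise; no stereocentre is involved.

Step 23
Reactants: 38 C4' acetate methyl ester
Product: 41 bicyclic lactol (3-hydroxy-2,7-dioxabicyclo[3.2.1]octane; epimer mixture at C3'), via triol 39 (not isolated), via dialdehyde 40 (not isolated)
Conditions: 2 M HCl, THF, rt; then phosphate buffer pH 7, NaIO4, THF/H2O, 0 °C → rt
Reagents that add atoms: none
Why: Acid hydrolysis removes the acetonide and the TES ether, Malaprade glycol cleavage opens the C1'–C3' bond, and the C6' hydroxyl and the two aldehydes fold up to the bridged lactol, in which C1' is fixed by the bicyclic geometry and which should be preferred over the isomer acetalised at C3' because only it holds CO2Me exo.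

Step 24
Reactants: 41 bicyclic lactol
Product: 42 target CNP0215240.1
Conditions: Dess–Martin periodinane, CH2Cl2, 0 °C → rt
Reagents that add atoms: none
Why: Dess–Martin oxidation of the lactol, the only free hydroxyl group, to the δ-lactone under neutral conditions that spare the alkene, the acetate, the ester and the acetal.

Compound list
1 | methyl 2-oxocyclopentane-1-carboxylate | COC(=O)C1CCCC1=O | starting material
2 | iodomethane | CI | starting material
3 | methyl (R)-1-methyl-2-oxocyclopentane-1-carboxylate | O=C1CCC[C@@]1(C)C(=O)OC | intermediate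
4 | methyl (R)-1-methyl-2-(trifluoromethylsulfonyloxy)cyclopent-2-ene-1-carboxylate | O=S(=O)(OC1=CCC[C@@]1(C)C(=O)OC)C(F)(F)F | intermediate
5 | (S)-5-(hydroxymethyl)-5-methylcyclopent-1-en-1-yl triflate | O=S(=O)(OC1=CCC[C@@]1(C)CO)C(F)(F)F | intermediate
6 | (S)-5-methyl-5-(triisopropylsilyloxymethyl)cyclopent-1-en-1-yl triflate | O=S(=O)(OC1=CCC[C@@]1(C)CO[Si](C(C)C)(C(C)C)C(C)C)C(F)(F)F | intermediate
7 | tributyl(1-ethoxyvinyl)stannane | C=C(OCC)[Sn](CCCC)(CCCC)CCCC | starting material
8 | (R)-1-(1-ethoxyvinyl)-5-methyl-5-(triisopropylsilyloxymethyl)cyclopent-1-ene (not isolated) | C=C(OCC)C1=CCC[C@@]1(C)CO[Si](C(C)C)(C(C)C)C(C)C | intermediate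
9 | (R)-1-[5-methyl-5-(triisopropylsilyloxymethyl)cyclopent-1-en-1-yl]ethanone | CC(=O)C1=CCC[C@@]1(C)CO[Si](C(C)C)(C(C)C)C(C)C | intermediate
10 | (R)-1-[1-(tert-butyldimethylsilyloxy)vinyl]-5-methyl-5-(triisopropylsilyloxymethyl)cyclopent-1-ene | C=C(O[Si](C)(C)C(C)(C)C)C1=CCC[C@@]1(C)CO[Si](C(C)C)(C(C)C)C(C)C | intermediate
11 | 3-methylbutan-2-one | CC(=O)C(C)C | starting material
12 | 3-bromo-3-methylbutan-2-one (not isolated) | CC(=O)C(C)(C)Br | intermediate
13 | 1,3-dibromo-3-methylbutan-2-one | BrCC(=O)C(C)(C)Br | intermediate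
14 | 1,1-dimethyl-2-oxidoallyl cation, zinc-bound (not isolated) | CC(C)=C([O-])[CH2+] | intermediate
15 | zwitterion after C2–C3 bond formation: zinc enolate at C4/C5 tethered to the O-silylated cyclopentenyl ketone (not isolated) | CC(C)=C([O-])CCC(=[O+][Si](C)(C)C(C)(C)C)C1=CCC[C@@]1(C)CO[Si](C(C)C)(C(C)C)C(C)C | intermediate
16 | 1-(tert-butyldimethylsilyloxy)-5,5,9-trimethyl-9-(triisopropylsilyloxymethyl)bicyclo[5.3.0]dec-1(10)-en-4-one (route numbering); H6 on the face of the CH2OTIPS arm, C5 cis to the C9 methyl | O=C1CCC(O[Si](C)(C)C(C)(C)C)=C2[C@](C)(CO[Si](C(C)C)(C(C)C)C(C)C)CC[C@H]2C1(C)C | intermediate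
17 | C4 alcohol of 16 (C4 epimers) | OC1CCC(O[Si](C)(C)C(C)(C)C)=C2[C@](C)(CO[Si](C(C)C)(C(C)C)C(C)C)CC[C@H]2C1(C)C | intermediate
18 | potassium O-(C4) xanthate of 17 (not isolated) | [K+].[S-]C(=S)OC1CCC(O[Si](C)(C)C(C)(C)C)=C2[C@](C)(CO[Si](C(C)C)(C(C)C)C(C)C)CC[C@H]2C1(C)C | intermediate
19 | O-(C4) S-methyl xanthate of 17 | CSC(=S)OC1CCC(O[Si](C)(C)C(C)(C)C)=C2[C@](C)(CO[Si](C(C)C)(C(C)C)C(C)C)CC[C@H]2C1(C)C | intermediate
20 | C4-deoxygenated C1=C10 TBS enol ether | C1CCC(O[Si](C)(C)C(C)(C)C)=C2[C@](C)(CO[Si](C(C)C)(C(C)C)C(C)C)CC[C@H]2C1(C)C | intermediate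
21 | cis-fused C1 ketone; H6 and H10 on the face of the CH2OTIPS arm, C1, C5 and the C9 methyl on the other face | O=C1CCCC(C)(C)[C@@H]2CC[C@@](C)(CO[Si](C(C)C)(C(C)C)C(C)C)[C@H]12 | intermediate
22 | C1-methylidene analogue of 21 | C=C1CCCC(C)(C)[C@@H]2CC[C@@](C)(CO[Si](C(C)C)(C(C)C)C(C)C)[C@H]12 | intermediate
23 | C9-hydroxymethyl cis-hydroazulene | C=C1CCCC(C)(C)[C@@H]2CC[C@@](C)(CO)[C@H]12 | intermediate
24 | C9-carbaldehyde (not isolated) | C=C1CCCC(C)(C)[C@@H]2CC[C@@](C)(C=O)[C@H]12 | intermediate
25 | C9-carboxylic acid | C=C1CCCC(C)(C)[C@@H]2CC[C@@](C)(C(=O)O)[C@H]12 | intermediate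
26 | N-acyloxyphthalimide of 25 | C=C1CCCC(C)(C)[C@@H]2CC[C@@](C)(C(=O)ON3C(=O)c4ccccc4C3=O)[C@H]12 | intermediate
27 | (3aR,6aR)-2,2-dimethyl-3a,6a-dihydrocyclopenta[d][1,3]dioxol-4-one | O=C1C=C[C@H]2OC(C)(C)O[C@@H]12 | starting material
28 | tertiary C9 radical of the cis-hydroazulene (not isolated) | C=C1CCCC(C)(C)[C@@H]2CC[C](C)[C@H]12 | intermediate
29 | acetonide cyclopentanone bearing the hydroazulen-9-yl group at C8', anti to the acetonide; C9–C8' bond on the H6/H10 face | C=C1CCCC(C)(C)[C@@H]2CC[C@@](C)([C@H]3CC(=O)[C@@H]4OC(C)(C)O[C@H]34)[C@H]12 | intermediate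
30 | methyl bromoacetate | COC(=O)CBr | starting material
31 | 29 with CH2CO2Me at C5', trans to C9 and cis to the acetonide | C=C1CCCC(C)(C)[C@@H]2CC[C@@](C)([C@H]3[C@H](CC(=O)OC)C(=O)[C@@H]4OC(C)(C)O[C@H]34)[C@H]12 | intermediate
32 | C4' alcohol of 31, OH cis to acetonide and side chain (not isolated) | C=C1CCCC(C)(C)[C@@H]2CC[C@@](C)([C@H]3[C@H](CC(=O)OC)[C@H](O)[C@@H]4OC(C)(C)O[C@H]34)[C@H]12 | intermediate
33 | cis-fused γ-lactone O4'–C(=O)–C6'H2–C5' | C=C1CCCC(C)(C)[C@@H]2CC[C@@](C)([C@H]3[C@@H]5CC(=O)O[C@@H]5[C@@H]4OC(C)(C)O[C@H]34)[C@H]12 | intermediate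
34 | C6'-hydroxy lactone, OH on the convex face (cis to H5') | C=C1CCCC(C)(C)[C@@H]2CC[C@@](C)([C@H]3[C@@H]5[C@@H](O)C(=O)O[C@@H]5[C@@H]4OC(C)(C)O[C@H]34)[C@H]12 | intermediate
35 | C6'-triethylsilyl ether of 34 | C=C1CCCC(C)(C)[C@@H]2CC[C@@](C)([C@H]3[C@@H]5[C@@H](O[Si](CC)(CC)CC)C(=O)O[C@@H]5[C@@H]4OC(C)(C)O[C@H]34)[C@H]12 | intermediate
36 | lithium carboxylate from lactone opening, C4'-OH free (not isolated) | [Li+].C=C1CCCC(C)(C)[C@@H]2CC[C@@](C)([C@H]3[C@H]([C@@H](O[Si](CC)(CC)CC)C(=O)[O-])[C@H](O)[C@@H]4OC(C)(C)O[C@H]34)[C@H]12 | intermediate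
37 | methyl ester of 36, C4'-OH free (not isolated) | C=C1CCCC(C)(C)[C@@H]2CC[C@@](C)([C@H]3[C@H]([C@@H](O[Si](CC)(CC)CC)C(=O)OC)[C@H](O)[C@@H]4OC(C)(C)O[C@H]34)[C@H]12 | intermediate
38 | C4' acetate of 37 | C=C1CCCC(C)(C)[C@@H]2CC[C@@](C)([C@H]3[C@H]([C@@H](O[Si](CC)(CC)CC)C(=O)OC)[C@H](OC(C)=O)[C@@H]4OC(C)(C)O[C@H]34)[C@H]12 | intermediate
39 | triol (C1'-OH, C3'-OH, C6'-OH) with the C4' acetate (not isolated) | C=C1CCCC(C)(C)[C@@H]2CC[C@@](C)([C@H]3[C@H]([C@@H](O)C(=O)OC)[C@H](OC(C)=O)[C@H](O)[C@@H]3O)[C@H]12 | intermediate
40 | C1',C3'-dialdehyde with free C6'-OH (not isolated) | C=C1CCCC(C)(C)[C@@H]2CC[C@@](C)([C@H](C=O)[C@H]([C@@H](O)C(=O)OC)[C@H](OC(C)=O)C=O)[C@H]12 | intermediate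
41 | bicyclic lactol, 3'-hydroxy analogue of the target (C3' epimers) | C=C1CCCC(C)(C)[C@@H]2CC[C@@](C)([C@@H]3[C@@H]4OC(O)[C@@H](OC(C)=O)[C@H]3[C@H](C(=O)OC)O4)[C@H]12 | intermediate
42 | methyl (1'S,4'S,5'R,6'R,8'R)-4'-acetoxy-3'-oxo-8'-[(6R,9R,10S)-5,5,9-trimethyl-1-methylidene-cis-bicyclo[5.3.0]decan-9-yl]-2',7'-dioxabicyclo[3.2.1]octane-6'-carboxylate (route numbering) | C=C1CCCC(C)(C)[C@@H]2CC[C@@](C)([C@@H]3[C@@H]4OC(=O)[C@@H](OC(C)=O)[C@H]3[C@H](C(=O)OC)O4)[C@H]12 | target

Total step count: 24. Longest linear sequence: 23 steps (steps 1–6 and 8–24; step 7 is a side branch).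

Steps most likely to fail

**1. Step 8.**
- What may go wrong:
  - The dibromide is reduced further before the diene captures the cation.
  - The silyl group is lost from the zwitterion before ring closure.
  - Closure occurs at C1 to a five-membered ring.
  - The facial bias at C6 is weak.
- The fallback sets out from 11 and 10 and returns at 16. It generates the three-carbon unit by ionisation instead of reduction.
- 11 is chlorinated at its tertiary carbon (SO2Cl2) to 3-chloro-3-methylbutan-2-one F1.
- Kinetic silylation (LiN(i-Pr)2, Me3SiCl, THF, −78 °C) gives [(3-chloro-3-methylbut-1-en-2-yl)oxy]trimethylsilane F2.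
- AgOSO2CF3 with 2,6-di-tert-butylpyridine in CH2Cl2 at −78 °C strips chloride in the presence of 10, giving the 1,1-dimethyl-2-(trimethylsiloxy)allyl cation F3.
- No reducing metal and no basic metal enolate is then present. After attack of C2 on the CH2 terminus, the closing nucleophile is a neutral tetrasubstituted enol silane (intramolecular Mukaiyama–Michael addition to C6). Loss of the trimethylsilyl group from the C4 oxygen delivers 16.
- Any C6 epimer is removed by chromatography at 16.

**2. Step 17.**
- What may go wrong: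
  - The hindered tertiary radical is reduced by the hydrogen donor before it is captured.
  - In the following step, enolisation strays to the acetonide side and the C1' oxygen is lost by elimination.
- The fallback sets out from 26 and 27 and returns at 31. It uses a more electrophilic acceptor and a regiospecific reductive route to the enolate.
- 27 is chlorinated at C5' (PhICl2, pyridine, CH2Cl2) to (3aR,6aR)-5-chloro-2,2-dimethyl-3a,6a-dihydrocyclopenta[d][1,3]dioxol-4-one F4.
- The same photoredox coupling with 26 gives the C5'-chloro ketone adduct F5.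
- Me2CuLi (THF, −78 °C) removes the chlorine to give only the C4'/C5' enolate, which is alkylated in the same flask with 30. The route is rejoined at 31 and steps 17 and 18 are replaced together.

**3. Step 12.**
- What may go wrong:
  - C10 is protonated from the wrong face.
  - The α-centre epimerises later at the ketone stage towards the trans-fused series.
- The fallback sets out from 20 and returns at 22. It never passes through an enolisable ketone and creates H10 and the methylidene group in one irreversible sigmatropic event.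
- 20 is converted with CsF and PhNTf2 (DME, rt) into the C1 vinyl triflate F6.
- Stille coupling with Bu3SnCH2OH (Pd(PPh3)4, LiCl, dioxane, 100 °C) gives the C1-hydroxymethyl C1=C10 alkene F7.
- Mitsunobu reaction with 2-nitrobenzenesulfonylhydrazide (PPh3, DEAD, THF, −30 °C) gives the N-allylic sulfonylhydrazine F8.
- On warming, F8 loses sulfinic acid to the allylic diazene F9.
- The retro-ene loss of nitrogen hands the diazene hydrogen to C10 across the more open H6 face while the double bond moves to C1=CH2, which gives 22 directly.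

Further compounds
F1 | step 8 | 3-chloro-3-methylbutan-2-one | CC(=O)C(C)(C)Cl
F2 | step 8 | [(3-chloro-3-methylbut-1-en-2-yl)oxy]trimethylsilane | C=C(O[Si](C)(C)C)C(C)(C)Cl
F3 | step 8 | 1,1-dimethyl-2-(trimethylsiloxy)allyl cation | C=C(O[Si](C)(C)C)[C+](C)C
F4 | step 17 | (3aR,6aR)-5-chloro-2,2-dimethyl-3a,6a-dihydrocyclopenta[d][1,3]dioxol-4-one | O=C1C(Cl)=C[C@H]2OC(C)(C)O[C@@H]12
F5 | step 17 | C5'-chloro ketone adduct (C5' epimers) | C=C1CCCC(C)(C)[C@@H]2CC[C@@](C)([C@H]3C(Cl)C(=O)[C@@H]4OC(C)(C)O[C@H]34)[C@H]12
F6 | step 12 | C1 vinyl triflate | C1CCC(OS(=O)(=O)C(F)(F)F)=C2[C@](C)(CO[Si](C(C)C)(C(C)C)C(C)C)CC[C@H]2C1(C)C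
F7 | step 12 | C1-hydroxymethyl C1=C10 alkene | C1CCC(CO)=C2[C@](C)(CO[Si](C(C)C)(C(C)C)C(C)C)CC[C@H]2C1(C)C
F8 | step 12 | N-allylic N-(2-nitrophenylsulfonyl)hydrazine | C1CCC(CN(N)S(=O)(=O)c3ccccc3[N+](=O)[O-])=C2[C@](C)(CO[Si](C(C)C)(C(C)C)C(C)C)CC[C@H]2C1(C)C
F9 | step 12 | allylic diazene | C1CCC(CN=N)=C2[C@](C)(CO[Si](C(C)C)(C(C)C)C(C)C)CC[C@H]2C1(C)C
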